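**Strategy**

Ring numbering: C1 ketone, C2=C3, C4 carbinol, C5 (side-chain carbon), C6 (CMe2). The key step exploits the unsubstituted cis C2H=C3H unit of the cyclohexenone ring: it lies between C1 and C4, both acyl carbons once the C4 methyl group is set aside. C1–C6–C5–C4 is therefore made as a 2-allyl-3,3-dimethylsuccinic bis(thioester) carrying the only pre-set stereocentre, C5, and is stitched to (Z)-1,2-bis(tributylstannyl)ethene by a double palladium/copper-mediated Liebeskind–Srogl acylation that forms C1–C2 and C3–C4 and closes the cyclohex-2-ene-1,4-dione in one operation. Methyllithium then adds to C4 anti to the C5 allyl group, which is finally converted into the (Z)-enone decanoate side chain.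

Key step: step 6

Remark: side-chain atoms are labelled C7H2–C8(=O)–C9(CH3)=C10H–C11H2–O; (Z)-1,2-bis(tributylstannyl)ethene and (Z)-3-iodobut-2-en-1-ol are assumed not to be stock items and are made in steps 5 and 9.

**Route**

Step 1
Reactants: 1 2,2-dimethylsuccinic anhydride; 2 (R)-4-benzyl-1,3-oxazolidin-2-one
Product: 4 4-[(4R)-4-benzyl-2-oxo-1,3-oxazolidin-3-yl]-2,2-dimethyl-4-oxobutanoic acid, via lithium oxazolidinide 3 (not isolated)
Conditions: n-BuLi, THF, −78 °C; then 1, −78 → 0 °C; 1 M HCl work-up
Reagents that add atoms: none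
Why: N-acylation of the lithiated oxazolidinone by ring opening of the cyclic anhydride should occur at the carbonyl remote from the gem-dimethyl carbon, the less hindered one, leaving the tertiary carboxylic acid free.

Step 2
Reactants: 4 imide acid
Product: 6 (3R)-3-{[(4R)-4-benzyl-2-oxo-1,3-oxazolidin-3-yl]carbonyl}-2,2-dimethylhex-5-enoic acid, via disodium enolate carboxylate 5 (not isolated)
Conditions: NaN(SiMe3)2 (2.2 equiv), THF, −78 °C; allyl iodide, −78 → −40 °C; 1 M HCl work-up
Reagents that add atoms: allyl iodide, C=CCI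
Why: Evans asymmetric alkylation: the chelated sodium (Z)-enolate is allylated on the face opposite the benzyl group, which sets C5 as R, while the hindered carboxylate can neither be acylated by the enolate nor compete for allyl iodide at low temperature.

Step 3
Reactants: 6 allylated imide acid
Product: 7 (3R)-3-[(ethylsulfanyl)carbonyl]-2,2-dimethylhex-5-enoic acid
Conditions: EtSH (4 equiv), n-BuLi (3 equiv), THF, 0 °C → rt; 1 M HCl work-up
Reagents that add atoms: ethanethiol, CCS
Why: Thiolate transacylation of the N-acyloxazolidinone removes the auxiliary as a thioester: attack at the ring carbamate is reversible whereas exocyclic cleavage releases the stabilised oxazolidinide, so the hindered acyl group should pass to sulfur without epimerising C5.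

Step 4
Reactants: 7 thioester acid
Product: 8 S,S'-diethyl (2R)-3,3-dimethyl-2-(prop-2-en-1-yl)butanebis(thioate)
Conditions: DCC, DMAP (cat.), EtSH, CH2Cl2, 0 °C → rt
Reagents that add atoms: ethanethiol, CCS
Why: Steglich thioesterification: the tertiary acid is activated by the carbodiimide and DMAP and captured by the thiol under near-neutral conditions that leave C5 untouched.

Step 5
Reactants: 9 acetylene; 10 hexabutylditin
Product: 11 (Z)-1,2-bis(tributylstannyl)ethene
Conditions: Pd(PPh3)4 (cat.), acetylene (1 atm), dioxane, 60 °C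
Reagents that add atoms: none
Why: Palladium-catalysed syn-distannylation of an alkyne: oxidative addition of the Sn–Sn bond to zerovalent palladium, insertion of acetylene and reductive elimination deliver both tin atoms to the same side, hence the Z alkene.

Step 6
Reactants: 8 bis(thioester); 11 (Z)-1,2-bis(tributylstannyl)ethene
Product: 13 (5R)-6,6-dimethyl-5-(prop-2-en-1-yl)cyclohex-2-ene-1,4-dione, via stannyl enone thioester 12 (not isolated)
Conditions: Pd2(dba)3 (5 mol %), tri(2-furyl)phosphine (20 mol %), CuOP(O)Ph2 (2.5 equiv), THF, 50 °C, high dilution, slow addition of 8 and 11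
Reagents that add atoms: none
Why: Zerovalent palladium inserts into the C(acyl)–S bond of the less hindered thioester (on C4) with the help of the copper phosphinate, which takes up the thiolate and activates the alkenylstannane for tin-to-metal transfer with retention of the Z geometry; reductive elimination gives the (Z)-β-stannyl enone 12, and the same sequence at the second thioester, now intramolecular, forms the remaining acyl–alkenyl bond. The closest known reaction type is the Liebeskind–Srogl ketone synthesis from thioesters and organostannanes, used twice on one bis-stannane in the manner of a Stille stitching annulation. The six-membered ring is closed by C–C reductive elimination from a seven-membered acyl(alkenyl)palladacycle, a formal [4+2] union of the C1–C6–C5–C4 bis-acyl unit with the C2=C3 unit that is possible only because the two-carbon unit is cis. No stereocentre is created, and C5, which is α to an acyl group, should survive because the medium is neutral and non-basic. The step needs ring closure to win over oligomerisation, which high dilution and the gem-dimethyl group at C6 should secure, and it needs no regiocontrol because the two ends of the C2 unit are equivalent, so either thioester may react first.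

Step 7
Reactants: 13 ene-dione
Product: 15 (4S,5R)-4,6,6-trimethyl-5-(prop-2-en-1-yl)-4-(triethylsilyloxy)cyclohex-2-en-1-one, via lithium alkoxide 14 (not isolated)
Conditions: MeLi (1.1 equiv), Et2O, −78 °C; then Et3SiOTf, −78 → 0 °C
Reagents that add atoms: methyllithium, [Li]C; triethylsilyl trifluoromethanesulfonate, CC[Si](CC)(CC)OS(=O)(=O)C(F)(F)F
Why: 1,2-Addition of an organolithium to a ketone followed by O-silylation: C1 is shielded by the adjacent quaternary C6, so MeLi should attack C4, and it should do so anti to the C5 allyl group and to the axial C6 methyl group, which places the oxygen cis to the C5 substituent (4S).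

Step 8
Reactants: 15 silyl ether
Product: 17 2-[(1R,2S)-2,6,6-trimethyl-5-oxo-2-(triethylsilyloxy)cyclohex-3-en-1-yl]acetaldehyde, via secondary ozonide 16 (not isolated)
Conditions: O3, CH2Cl2, −78 °C, stopped at the first trace of blue; then PPh3, −78 °C → rt
Reagents that add atoms: ozone, [O-][O+]=O
Why: Ozonolysis with reductive work-up: the electron-rich terminal alkene reacts far faster than the electron-poor, hindered C2=C3 enone bond, and the silyl ether keeps the aldehyde from closing to a lactol on the C4 oxygen.

Step 9
Reactants: 18 but-2-yn-1-ol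
Product: 20 (Z)-3-iodobut-2-en-1-ol, via cyclic alkenylalanate 19 (not isolated)
Conditions: NaAlH2(OCH2CH2OCH3)2, THF, 0 °C → rt; then I2, THF, −78 → 0 °C
Reagents that add atoms: iodine, II
Why: Alkoxide-directed trans-hydroalumination of a propargylic alcohol and iodinolysis with retention: aluminium is delivered to C3 within a five-membered ring, so iodine ends up cis to the CH2OH group (Z).

Step 10
Reactants: 20 (Z)-3-iodobut-2-en-1-ol; 21 decanoyl chloride
Product: 22 (Z)-3-iodobut-2-en-1-yl decanoate
Conditions: pyridine, DMAP (cat.), CH2Cl2, 0 °C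
Reagents that add atoms: none
Why: Acylation of a primary alcohol by an acid chloride under nucleophilic catalysis leaves the alkenyl iodide untouched.

Step 11
Reactants: 17 aldehyde; 22 alkenyl iodide
Product: 24 (2Z)-4-hydroxy-3-methyl-5-[(1R,2S)-2,6,6-trimethyl-5-oxo-2-(triethylsilyloxy)cyclohex-3-en-1-yl]pent-2-en-1-yl decanoate (both C8 epimers), via alkenylchromium dichloride 23 (not isolated)
Conditions: CrCl2 (4 equiv), NiCl2 (2 mol %), DMF, rt
Reagents that add atoms: none
Why: Nozaki–Hiyama–Kishi reaction: zerovalent nickel inserts into the C–I bond with retention of the trisubstituted alkene geometry and hands the alkenyl group to chromium, which adds to the aldehyde but not to the enone or the esters; the new C8 carbinol centre forms as a mixture that the next step removes.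

Step 12
Reactants: 24 allylic alcohol
Product: 25 (2Z)-3-methyl-4-oxo-5-[(1R,2S)-2,6,6-trimethyl-5-oxo-2-(triethylsilyloxy)cyclohex-3-en-1-yl]pent-2-en-1-yl decanoate
Conditions: Dess–Martin periodinane, NaHCO3, CH2Cl2, 0 °C → rt
Reagents that add atoms: none
Why: Dess–Martin oxidation of the secondary allylic alcohol under buffered conditions should give the (Z)-enone without alkene isomerisation and erases the C8 stereocentre.

Step 13
Reactants: 25 silyl-protected enone
Product: 26 (2Z)-5-[(1R,2S)-2-hydroxy-2,6,6-trimethyl-5-oxocyclohex-3-en-1-yl]-3-methyl-4-oxopent-2-en-1-yl decanoate (target)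
Conditions: HF·pyridine, THF/pyridine, 0 °C → rt
Reagents that add atoms: none
Why: Fluoride-mediated cleavage of the tertiary triethylsilyl ether under buffered conditions should spare the allylic ester, the (Z)-enone and the tertiary allylic alcohol.

**Compound list**

1 | 2,2-dimethylsuccinic anhydride | CC1(C)CC(=O)OC1=O | starting material
2 | (R)-4-benzyl-1,3-oxazolidin-2-one | O=C1N[C@H](Cc2ccccc2)CO1 | starting material
3 | lithium (4R)-4-benzyl-2-oxo-1,3-oxazolidin-3-ide (not isolated) | [Li+].O=C1[N-][C@H](Cc2ccccc2)CO1 | intermediate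
4 | 4-[(4R)-4-benzyl-2-oxo-1,3-oxazolidin-3-yl]-2,2-dimethyl-4-oxobutanoic acid | OC(=O)C(C)(C)CC(=O)N1[C@H](Cc2ccccc2)COC1=O | intermediate
5 | disodium (Z)-enolate carboxylate of 4 (not isolated) | [Na+].[Na+].[O-]C(=O)C(C)(C)/C=C(\[O-])N1[C@H](Cc2ccccc2)COC1=O | intermediate
6 | (3R)-3-{[(4R)-4-benzyl-2-oxo-1,3-oxazolidin-3-yl]carbonyl}-2,2-dimethylhex-5-enoic acid | OC(=O)C(C)(C)[C@@H](CC=C)C(=O)N1[C@H](Cc2ccccc2)COC1=O | intermediate
7 | (3R)-3-[(ethylsulfanyl)carbonyl]-2,2-dimethylhex-5-enoic acid | CCSC(=O)[C@H](CC=C)C(C)(C)C(=O)O | intermediate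
8 | S,S'-diethyl (2R)-3,3-dimethyl-2-(prop-2-en-1-yl)butanebis(thioate) | CCSC(=O)[C@H](CC=C)C(C)(C)C(=O)SCC | intermediate
9 | acetylene | C#C | starting material
10 | hexabutylditin | CCCC[Sn](CCCC)(CCCC)[Sn](CCCC)(CCCC)CCCC | starting material
11 | (Z)-1,2-bis(tributylstannyl)ethene | CCCC[Sn](CCCC)(CCCC)/C=C\[Sn](CCCC)(CCCC)CCCC | intermediate
12 | S-ethyl (3R,5Z)-2,2-dimethyl-4-oxo-3-(prop-2-en-1-yl)-6-(tributylstannyl)hex-5-enethioate (not isolated) | CCSC(=O)C(C)(C)[C@@H](CC=C)C(=O)/C=C\[Sn](CCCC)(CCCC)CCCC | intermediate
13 | (5R)-6,6-dimethyl-5-(prop-2-en-1-yl)cyclohex-2-ene-1,4-dione (target ring numbering) | C=CC[C@@H]1C(C)(C)C(=O)C=CC1=O | intermediate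
14 | lithium (1S,6R)-1,5,5-trimethyl-4-oxo-6-(prop-2-en-1-yl)cyclohex-2-en-1-olate (not isolated) | [Li+].C=CC[C@@H]1C(C)(C)C(=O)C=C[C@]1(C)[O-] | intermediate
15 | (4S,5R)-4,6,6-trimethyl-5-(prop-2-en-1-yl)-4-(triethylsilyloxy)cyclohex-2-en-1-one | C=CC[C@@H]1C(C)(C)C(=O)C=C[C@]1(C)O[Si](CC)(CC)CC | intermediate
16 | secondary ozonide (1,2,4-trioxolane) of 15, mixture at the trioxolane carbon (not isolated) | C1OOC(O1)C[C@@H]2C(C)(C)C(=O)C=C[C@]2(C)O[Si](CC)(CC)CC | intermediate
17 | 2-[(1R,2S)-2,6,6-trimethyl-5-oxo-2-(triethylsilyloxy)cyclohex-3-en-1-yl]acetaldehyde | O=CC[C@@H]1C(C)(C)C(=O)C=C[C@]1(C)O[Si](CC)(CC)CC | intermediate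
18 | but-2-yn-1-ol | CC#CCO | starting material
19 | sodium 2,2-bis(2-methoxyethoxy)-3-methyl-2,5-dihydro-1,2-oxaluminol-2-uide, cyclic (Z)-alkenylalanate (not isolated) | [Na+].CC1=CCO[Al-]1(OCCOC)OCCOC | intermediate
20 | (Z)-3-iodobut-2-en-1-ol | OC/C=C(/C)I | intermediate
21 | decanoyl chloride | CCCCCCCCCC(Cl)=O | starting material
22 | (Z)-3-iodobut-2-en-1-yl decanoate | CCCCCCCCCC(=O)OC/C=C(/C)I | intermediate
23 | [(2Z)-4-(decanoyloxy)but-2-en-2-yl]chromium dichloride (not isolated) | CCCCCCCCCC(=O)OC/C=C(/C)[Cr](Cl)Cl | intermediate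
24 | (2Z)-4-hydroxy-3-methyl-5-[(1R,2S)-2,6,6-trimethyl-5-oxo-2-(triethylsilyloxy)cyclohex-3-en-1-yl]pent-2-en-1-yl decanoate (both C8 epimers) | CCCCCCCCCC(=O)OC/C=C(/C)C(O)C[C@@H]1C(C)(C)C(=O)C=C[C@]1(C)O[Si](CC)(CC)CC | intermediate
25 | (2Z)-3-methyl-4-oxo-5-[(1R,2S)-2,6,6-trimethyl-5-oxo-2-(triethylsilyloxy)cyclohex-3-en-1-yl]pent-2-en-1-yl decanoate | CCCCCCCCCC(=O)OC/C=C(/C)C(=O)C[C@@H]1C(C)(C)C(=O)C=C[C@]1(C)O[Si](CC)(CC)CC | intermediate
26 | (2Z)-5-[(1R,2S)-2-hydroxy-2,6,6-trimethyl-5-oxocyclohex-3-en-1-yl]-3-methyl-4-oxopent-2-en-1-yl decanoate | CCCCCCCCCC(=O)OC/C=C(/C)C(=O)C[C@@H]1C(C)(C)C(=O)C=C[C@]1(C)O | target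

**Step count and risks**

Total steps: 13. Longest linear sequence: 10 steps (steps 1–4, 6–8, 11–13).

Step 6 (double acylative ring closure). What may go wrong: the sequence may stall at 12 because oxidative addition into the neopentyl-type thioester on C1 is slow. Oligomerisation, protodestannylation, insertion of the allyl group into the acylpalladium species or conjugate addition of thiolate to the ene-dione could then take over. Fallback (anionic stitching, from 8 back to 13): 8 is converted with MeNHOMe·HCl and i-PrMgCl (THF, −20 °C → rt) into the bis(N-methoxy-N-methylamide) F1. At −78 °C F1 is added to (Z)-2-(tributylstannyl)ethenyllithium F2, made from 11 and one equivalent of n-BuLi. F2 should add to the less hindered amide and stop at the chelated lithium hemiaminalate F3. A second equivalent of n-BuLi then effects tin–lithium exchange, which at −78 °C should outrun attack on the shielded C1 amide, and the alkenyllithium closes onto that amide to give the dilithium bis(hemiaminalate) F4. Aqueous NH4Cl releases 13.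

Step 7 (methyl addition). What may go wrong: attack at C1 instead of C4, approach syn to the allyl group (poor facial selectivity), or enolisation at C5 with erosion of optical purity. Fallback (C4 set before ring closure, from 8 back to 15): 8 is coupled with an excess of 11 under the catalyst system of step 6 at room temperature with one equivalent of CuOP(O)Ph2, and the mono-coupled (Z)-β-stannyl enone 12 is isolated. MeMgBr (THF, −78 °C) adds to its ketone under Felkin–Anh control (CMe2 group anti to the nucleophile), which should give the same C4 configuration, and the alkoxide closes onto the thioester to give the stannylalkenyl γ-lactone F5. Iododestannylation (I2, CH2Cl2, 0 °C) gives the (Z)-iodoalkenyl lactone F6. t-BuLi (2 equiv, Et2O, −100 °C) effects iodine–lithium exchange and the alkenyllithium attacks the lactone carbonyl (Parham-type cyclisation). The bridged hemiketal alkoxide opens to the lithium alkoxide 14, and Et3SiOTf gives 15.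

Step 2 (alkylation of the hindered dianion). What may go wrong: slow C-alkylation next to the quaternary carbon, competing O-allylation of the carboxylate, or loss of the auxiliary from the enolate through a ketene. Fallback ([3,3] shift instead of enolate alkylation, from 1 back to 8): 1 is opened with allyl alcohol (Et3N, DMAP, CH2Cl2) at the less hindered carbonyl to give the allyl half-ester F7. DCC, DMAP and EtSH convert its tertiary acid into the allyl ester thioester F8. An enantioselective Ireland–Claisen rearrangement of the boron enolate then moves the allyl group to C5 and gives the thioester acid F9. The enolate is formed with a chiral 2-bromo-4,5-diphenyl-1,3-bis(arylsulfonyl)-1,3,2-diazaborolidine and i-Pr2NEt (CH2Cl2, −78 → 4 °C), the controller enantiomer being chosen to give R at C5. DCC, DMAP and EtSH give 8.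

**Further compounds**

F1 | step 6 | (2R)-N1,N4-dimethoxy-N1,N4,3,3-tetramethyl-2-(prop-2-en-1-yl)butanediamide | CON(C)C(=O)[C@H](CC=C)C(C)(C)C(=O)N(C)OC
F2 | step 6 | (Z)-2-(tributylstannyl)ethenyllithium | [Li]/C=C\[Sn](CCCC)(CCCC)CCCC
F3 | step 6 | lithium hemiaminalate from addition of F2 to the C4 amide of F1 (not isolated, mixture at the new carbon) | [Li+].CON(C)C(=O)C(C)(C)[C@@H](CC=C)C([O-])(N(C)OC)/C=C\[Sn](CCCC)(CCCC)CCCC
F4 | step 6 | dilithium bis(hemiaminalate) of 13 (not isolated) | [Li+].[Li+].C=CC[C@@H]1C(C)(C)C([O-])(N(C)OC)C=CC1([O-])N(C)OC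
F5 | step 7 | (4R,5R)-3,3,5-trimethyl-4-(prop-2-en-1-yl)-5-[(Z)-2-(tributylstannyl)ethenyl]oxolan-2-one | C=CC[C@@H]1C(C)(C)C(=O)O[C@@]1(C)/C=C\[Sn](CCCC)(CCCC)CCCC
F6 | step 7 | (4R,5R)-5-[(Z)-2-iodoethenyl]-3,3,5-trimethyl-4-(prop-2-en-1-yl)oxolan-2-one | C=CC[C@@H]1C(C)(C)C(=O)O[C@@]1(C)/C=C\I
F7 | step 2 | 2,2-dimethyl-4-oxo-4-(prop-2-en-1-yloxy)butanoic acid | C=CCOC(=O)CC(C)(C)C(=O)O
F8 | step 2 | prop-2-en-1-yl 4-(ethylsulfanyl)-3,3-dimethyl-4-oxobutanoate | C=CCOC(=O)CC(C)(C)C(=O)SCC
F9 | step 2 | (2R)-4-(ethylsulfanyl)-3,3-dimethyl-4-oxo-2-(prop-2-en-1-yl)butanoic acid | OC(=O)[C@H](CC=C)C(C)(C)C(=O)SCC
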